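With germacrane numbering (C1 ketone, C2=C3, C4=C15 methylene, C5–OH, C6–O lactone, C7, C8 ester, C9, C10 with C14), the target is cut at C5–C6 inside the ten-membered carbocycle C1–C10. C15=C4–C5(OH)–C6(O) is a but-3-ene-1,2-diol, the retron of a γ-oxyallyl-metal addition to an aldehyde. The precursor is an open dialdehyde: the 3(2H)-furanone (O, C3, C2, C1, C10) carries a 2-substituted acrolein (C15, C4, C5) and, via C9–C7, the C6 aldehyde. CrCl2/Et3SiCl turns the enal into a γ-siloxyallylchromium that adds to C6, closing the ring, setting C5 and C6 and restoring C4=C15 in one operation.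

Key step: step 15

Remark: for step 11 the non-chelated course of the allylindium addition (aldehyde anti to the allylic C–O bond of the dioxolane) is assumed; this decides that (R)-glyceraldehyde acetonide is the enantiomer needed.

Step 1
Reactants: 1 acrolein diethyl acetal
Product: 3 2-bromo-3,3-diethoxyprop-1-ene, via 2,3-dibromo-1,1-diethoxypropane 2 (not isolated)
Conditions: Br2, CH2Cl2, −78 → 0 °C; then KOC(CH3)3, THF, 0 °C
Reagents that add atoms: bromine BrBr
Why: Bromine adds to the vinyl group and base-induced E2 loss of HBr removes the more acidic C–H next to the acetal, which should give the 2-bromoalkene (bromination–dehydrobromination).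

Step 2
Reactants: 3 2-bromo-3,3-diethoxyprop-1-ene; 4 ethynyltrimethylsilane
Product: 5 [3-(diethoxymethyl)but-3-en-1-yn-1-yl]trimethylsilane
Conditions: Pd(PPh3)2Cl2 (3 mol %), CuI (5 mol %), iPr2NH, THF, rt
Reagents that add atoms: none
Why: Sonogashira coupling of the vinyl bromide with the terminal alkyne forms the future C3–C4 bond under basic conditions that leave the acetal untouched.

Step 3
Reactants: 5 silylated enyne
Product: 6 3-(diethoxymethyl)but-3-en-1-yne
Conditions: K2CO3 (cat.), MeOH, 0 °C
Reagents that add atoms: none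
Why: Carbonate-catalysed methanolysis of the alkynyl C–Si bond (protodesilylation) should free the terminal alkyne that later supplies C2 and C3.

Step 4
Reactants: 7 (R)-2,2-dimethyl-1,3-dioxolane-4-carbaldehyde; 8 tert-butyl acrylate
Product: 9 tert-butyl 2-{[(4R)-2,2-dimethyl-1,3-dioxolan-4-yl](hydroxy)methyl}prop-2-enoate (both carbinol epimers)
Conditions: 3-hydroxyquinuclidine (0.3 equiv), MeOH, rt
Reagents that add atoms: none
Why: The Morita–Baylis–Hillman reaction joins the aldehyde carbon (future C7) to the acrylate α-carbon (C11); the new carbinol centre is formed as a mixture that step 5 erases, while the dioxolane centre (future C6) is not touched.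

Step 5
Reactants: 9 Morita–Baylis–Hillman alcohol
Product: 10 tert-butyl (2Z)-2-(bromomethyl)-3-[(4S)-2,2-dimethyl-1,3-dioxolan-4-yl]prop-2-enoate
Conditions: N-bromosuccinimide, Me2S, CH2Cl2, 0 °C → rt
Reagents that add atoms: N-bromosuccinimide O=C1CCC(=O)N1Br
Why: Corey–Kim-type activation of the alcohol as an alkoxysulfonium ion and SN2′ attack of bromide should give the thermodynamically favoured (Z)-2-(bromomethyl)alkenoate with allylic transposition and no acid to endanger the acetonide.

Step 6
Reactants: 11 (S)-citramalic acid
Product: 12 2-[(4S)-2,2,4-trimethyl-5-oxo-1,3-dioxolan-4-yl]acetic acid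
Conditions: 2,2-dimethoxypropane, TsOH·H2O (cat.), rt
Reagents that add atoms: 2,2-dimethoxypropane COC(C)(C)OC
Why: Acid-catalysed acetalisation engages only the α-hydroxy acid as the five-membered dioxolanone and leaves the β-carboxyl (future C8) free; the chiral-pool stereocentre (future C10, S) is not involved.

Step 7
Reactants: 12 dioxolanone acid
Product: 14 (3S)-3-hydroxy-3-methyloxolan-2-one, via hydroxyethyl dioxolanone 13 (not isolated)
Conditions: BH3·SMe2, THF, 0 °C → rt; MeOH; then TsOH·H2O (cat.), CH2Cl2, rt
Reagents that add atoms: none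
Why: Borane reduces the free carboxylic acid chemoselectively beside the dioxolanone, and acid then drives translactonisation to the γ-lactone with loss of acetone (chemoselective borane reduction, lactonisation).

Step 8
Reactants: 14 hydroxy lactone; 6 3-(diethoxymethyl)but-3-en-1-yne
Product: 15 (6S)-2-(diethoxymethyl)-6,8-dihydroxy-6-methyloct-1-en-3-yn-5-one (in equilibrium with its five-membered lactol)
Conditions: 6 (2.3 equiv), n-BuLi (2.2 equiv), THF, −78 °C; then 14, −78 → −30 °C; aq. NH4Cl
Reagents that add atoms: none
Why: After the first equivalent has deprotonated the tertiary hydroxyl, the lithium acetylide adds once to the lactone carbonyl because the tetrahedral lithium alkoxide survives until work-up (acetylide addition to a lactone), forming the C1–C2 bond.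

Step 9
Reactants: 15 γ-hydroxy ynone
Product: 16 (2S)-5-(3,3-diethoxyprop-1-en-2-yl)-2-(2-hydroxyethyl)-2-methylfuran-3(2H)-one
Conditions: (4-CF3C6H4)3PAuCl (2 mol %), AgOSO2CF3 (2 mol %), toluene, rt
Reagents that add atoms: none
Why: Monovalent gold activates the alkyne for 5-endo-dig attack of the tertiary C10 hydroxyl on C3 and protodeauration should give the 3(2H)-furanone (gold-catalysed cycloisomerisation of a γ-hydroxy ynone), the seven-membered alternative through the primary hydroxyl being slower.

Step 10
Reactants: 16 furanone alcohol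
Product: 17 2-[(2S)-5-(3,3-diethoxyprop-1-en-2-yl)-2-methyl-3-oxo-2,3-dihydrofuran-2-yl]acetaldehyde
Conditions: Dess–Martin periodinane, NaHCO3, CH2Cl2, 0 °C → rt; used crude
Reagents that add atoms: none
Why: Dess–Martin oxidation under buffered, amine-free conditions should give the C8 aldehyde without β-elimination of the furanone oxygen and without acetal hydrolysis.

Step 11
Reactants: 17 furanone aldehyde; 10 (Z)-allylic bromide
Product: 18 tert-butyl (3R,4R)-5-[(2S)-5-(3,3-diethoxyprop-1-en-2-yl)-2-methyl-3-oxo-2,3-dihydrofuran-2-yl]-3-[(4S)-2,2-dimethyl-1,3-dioxolan-4-yl]-4-hydroxy-2-methylidenepentanoate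
Conditions: indium powder, DMF, rt; aq. NaHCO3
Reagents that add atoms: none
Why: In this Barbier allylation the (Z)-allylindium from 10 should add through its γ-carbon in a chair Zimmerman–Traxler transition state to give the 7,8-syn adduct with the C11=C13 methylene, while the aldehyde approaches the allyl face anti to the allylic C–O bond of the dioxolane (its C–H eclipsing the alkene to avoid allylic 1,3-strain), so that C7 and C8 are set as R,R by reagent control over the remote C10 centre.

Step 12
Reactants: 18 hydroxy ester; 19 3-methylbutanoic (isovaleric) anhydride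
Product: 20 tert-butyl (3R,4R)-5-[(2S)-5-(3,3-diethoxyprop-1-en-2-yl)-2-methyl-3-oxo-2,3-dihydrofuran-2-yl]-3-[(4S)-2,2-dimethyl-1,3-dioxolan-4-yl]-4-(3-methylbutanoyloxy)-2-methylidenepentanoate
Conditions: DMAP (cat.), Et3N, CH2Cl2, rt
Reagents that add atoms: none
Why: DMAP-catalysed acylation of the only free hydroxyl installs the C8 isovalerate, the tert-butyl ester having kept the C8 hydroxyl from lactonising beforehand.

Step 13
Reactants: 20 isovalerate
Product: 21 tert-butyl (3S,4R)-3-[(1S)-1,2-dihydroxyethyl]-4-(3-methylbutanoyloxy)-2-methylidene-5-[(2S)-2-methyl-3-oxo-5-(3-oxoprop-1-en-2-yl)-2,3-dihydrofuran-2-yl]pentanoate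
Conditions: AcOH/THF/H2O (3:1:1), 40 °C
Reagents that add atoms: water O
Why: Aqueous acetic acid should hydrolyse the diethyl acetal to the C5 enal and the terminal acetonide to the 1,2-diol (acetal hydrolysis) while the tert-butyl ester and the isovalerate survive.

Step 14
Reactants: 21 diol enal
Product: 22 tert-butyl (3R,4R)-3-formyl-4-(3-methylbutanoyloxy)-2-methylidene-5-[(2S)-2-methyl-3-oxo-5-(3-oxoprop-1-en-2-yl)-2,3-dihydrofuran-2-yl]pentanoate
Conditions: NaIO4 on silica gel, CH2Cl2, rt; filtered and used at once
Reagents that add atoms: none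
Why: Malaprade glycol cleavage unveils the C6 aldehyde under neutral, essentially non-aqueous conditions, which should protect the epimerisable C7 centre and the β-acyloxy group, the temporary dioxolane carbon leaving as formaldehyde.

Step 15
Reactants: 22 dialdehyde
Product: 24 ten-membered carbocycle with C5–OSiEt3 and C6–OH (tert-butyl ester), via siloxyallylchromium 23 (not isolated)
Conditions: CrCl2 (6 equiv), Et3SiCl (3 equiv), DMF, rt, 22 added by syringe pump to 0.002 M; aq. NaHCO3
Reagents that add atoms: chlorotriethylsilane CC[Si](Cl)(CC)CC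
Why: This is a chromium-mediated cross-pinacol-type coupling (Takai–Utimoto type) run in ring-closing mode: two single-electron transfers from divalent chromium to the silyl-activated enal, the most easily reduced carbonyl of 22, give the γ-siloxyallylchromium 23 (trivalent chromium on C15), which adds through its γ-carbon C5 to the C6 aldehyde in a six-membered chair transition state (SE2′) and so returns the C4=C15 methylene. The closest known reactions are the intermolecular chromium-mediated cross-pinacol coupling of 2-substituted acroleins with aldehydes and chromium-mediated ring-closing allylations that form ten-membered germacranolide rings. The step closes the ten-membered carbocycle C1–C10 (equally the nine-membered oxa-bridged ring through the furanone oxygen) as a 10-exo-trig addition to the aldehyde, the rigid furanone holding the arms on C3 and C10 close together. C5 is controlled by the enol-ether geometry (the s-trans enal places OSiEt3 trans to CH2Cr, equatorial in the chair) and C6 by the C7 centre (C7 equatorial, Felkin–Anh approach with the C8 branch anti to the incoming carbon), which together should give the 5,6-anti (5R,6S) product with O6 and C11 placed for the trans-lactone. The step needs reduction of the enal in preference to the C6 aldehyde, the furanone and the acrylate, secured by conjugation and silyl activation, and cyclisation in preference to oligomerisation, secured by slow addition to high dilution. The mild, non-basic medium protects the C7–H and the β-isovaleryloxy group of the aldehyde.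

Step 16
Reactants: 24 silyl ether hydroxy ester
Product: 25 CNP0409337.1
Conditions: CF3CO2H/CH2Cl2 (1:4), 0 °C → rt; aq. NaHCO3
Reagents that add atoms: none
Why: Acidolysis should cleave the triethylsilyl ether and the tert-butyl ester (as 2-methylpropene), and the liberated acid closes the five-membered lactone onto the γ-hydroxyl O6 in preference to the six-membered ring through O5 (acid-mediated deprotection and lactonisation).

Compound list
1 | acrolein diethyl acetal (3,3-diethoxyprop-1-ene) | C=CC(OCC)OCC | starting material
2 | 2,3-dibromo-1,1-diethoxypropane | BrCC(Br)C(OCC)OCC | intermediate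
3 | 2-bromo-3,3-diethoxyprop-1-ene | C=C(Br)C(OCC)OCC | intermediate
4 | ethynyltrimethylsilane | C#C[Si](C)(C)C | starting material
5 | [3-(diethoxymethyl)but-3-en-1-yn-1-yl]trimethylsilane | C=C(C#C[Si](C)(C)C)C(OCC)OCC | intermediate
6 | 3-(diethoxymethyl)but-3-en-1-yne | C=C(C#C)C(OCC)OCC | intermediate
7 | (R)-2,2-dimethyl-1,3-dioxolane-4-carbaldehyde | O=C[C@H]1COC(C)(C)O1 | starting material
8 | tert-butyl acrylate | C=CC(=O)OC(C)(C)C | starting material
9 | tert-butyl 2-{[(4R)-2,2-dimethyl-1,3-dioxolan-4-yl](hydroxy)methyl}prop-2-enoate, both carbinol epimers | C=C(C(=O)OC(C)(C)C)C(O)[C@H]1COC(C)(C)O1 | intermediate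
10 | tert-butyl (2Z)-2-(bromomethyl)-3-[(4S)-2,2-dimethyl-1,3-dioxolan-4-yl]prop-2-enoate | BrC/C(=C\[C@H]1COC(C)(C)O1)C(=O)OC(C)(C)C | intermediate
11 | (S)-citramalic acid | C[C@](O)(CC(=O)O)C(=O)O | starting material
12 | 2-[(4S)-2,2,4-trimethyl-5-oxo-1,3-dioxolan-4-yl]acetic acid | C[C@@]1(CC(=O)O)OC(C)(C)OC1=O | intermediate
13 | (5S)-5-(2-hydroxyethyl)-2,2,5-trimethyl-1,3-dioxolan-4-one | C[C@@]1(CCO)OC(C)(C)OC1=O | intermediate
14 | (3S)-3-hydroxy-3-methyloxolan-2-one | C[C@]1(O)CCOC1=O | intermediate
15 | (6S)-2-(diethoxymethyl)-6,8-dihydroxy-6-methyloct-1-en-3-yn-5-one | C=C(C(OCC)OCC)C#CC(=O)[C@@](C)(O)CCO | intermediate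
16 | (2S)-5-(3,3-diethoxyprop-1-en-2-yl)-2-(2-hydroxyethyl)-2-methylfuran-3(2H)-one | C=C(C(OCC)OCC)C1=CC(=O)[C@](C)(CCO)O1 | intermediate
17 | 2-[(2S)-5-(3,3-diethoxyprop-1-en-2-yl)-2-methyl-3-oxo-2,3-dihydrofuran-2-yl]acetaldehyde | C=C(C(OCC)OCC)C1=CC(=O)[C@](C)(CC=O)O1 | intermediate
18 | tert-butyl (3R,4R)-5-[(2S)-5-(3,3-diethoxyprop-1-en-2-yl)-2-methyl-3-oxo-2,3-dihydrofuran-2-yl]-3-[(4S)-2,2-dimethyl-1,3-dioxolan-4-yl]-4-hydroxy-2-methylidenepentanoate | C=C(C(=O)OC(C)(C)C)[C@@H]([C@H]1COC(C)(C)O1)[C@H](O)C[C@]1(C)OC(=CC1=O)C(=C)C(OCC)OCC | intermediate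
19 | 3-methylbutanoic (isovaleric) anhydride | CC(C)CC(=O)OC(=O)CC(C)C | starting material
20 | tert-butyl (3R,4R)-5-[(2S)-5-(3,3-diethoxyprop-1-en-2-yl)-2-methyl-3-oxo-2,3-dihydrofuran-2-yl]-3-[(4S)-2,2-dimethyl-1,3-dioxolan-4-yl]-4-(3-methylbutanoyloxy)-2-methylidenepentanoate | C=C(C(=O)OC(C)(C)C)[C@@H]([C@H]1COC(C)(C)O1)[C@H](OC(=O)CC(C)C)C[C@]1(C)OC(=CC1=O)C(=C)C(OCC)OCC | intermediate
21 | tert-butyl (3S,4R)-3-[(1S)-1,2-dihydroxyethyl]-4-(3-methylbutanoyloxy)-2-methylidene-5-[(2S)-2-methyl-3-oxo-5-(3-oxoprop-1-en-2-yl)-2,3-dihydrofuran-2-yl]pentanoate | C=C(C(=O)OC(C)(C)C)[C@@H]([C@H](O)CO)[C@H](OC(=O)CC(C)C)C[C@]1(C)OC(=CC1=O)C(=C)C=O | intermediate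
22 | tert-butyl (3R,4R)-3-formyl-4-(3-methylbutanoyloxy)-2-methylidene-5-[(2S)-2-methyl-3-oxo-5-(3-oxoprop-1-en-2-yl)-2,3-dihydrofuran-2-yl]pentanoate | C=C(C(=O)OC(C)(C)C)[C@@H](C=O)[C@H](OC(=O)CC(C)C)C[C@]1(C)OC(=CC1=O)C(=C)C=O | intermediate
23 | γ-siloxyallylchromium species: dichlorochromium on C15, C4=C5 enol triethylsilyl ether with OSiEt3 trans to CH2Cr, C6 aldehyde intact | O=C[C@H](C(=C)C(=O)OC(C)(C)C)[C@H](OC(=O)CC(C)C)C[C@]1(C)OC(=CC1=O)/C(C[Cr](Cl)Cl)=C\O[Si](CC)(CC)CC | intermediate
24 | tert-butyl 2-[6-hydroxy-10-methyl-8-(3-methylbutanoyloxy)-4-methylidene-1-oxo-5-(triethylsilyloxy)-3,10-epoxycyclodec-2-en-7-yl]prop-2-enoate (target numbering; C5, C6, C7, C8 and C10 arranged as in the target) | O[C@H]2[C@H](C(=C)C(=O)OC(C)(C)C)[C@H](OC(=O)CC(C)C)C[C@]1(C)OC(=CC1=O)C(=C)[C@H]2O[Si](CC)(CC)CC | intermediate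
25 | CNP0409337.1, (5R,6S,7R,8R,10S)-5-hydroxy-8-(3-methylbutanoyloxy)-1-oxo-3,10-epoxygermacra-2,4(15),11(13)-trien-12,6-olide | C=C1C(=O)O[C@H]2[C@H]1[C@H](OC(=O)CC(C)C)C[C@]1(C)OC(=CC1=O)C(=C)[C@H]2O | target

Total step count: 16. Longest linear sequence: 12 steps (1 → 3 → 5 → 6, then steps 8 to 16); the branch from 11 runs 11 steps and the branch from 7 runs 8 steps.

Steps most likely to fail

1. Step 15 (ring closure). Intermolecular coupling and oligomerisation may outrun cyclisation, the cross-conjugated furanone may be reduced, and facial selectivity at C5 or C6 may be poor in the medium-ring transition state. Fallback: from dialdehyde 22, an SmI2-mediated intramolecular pinacol coupling (THF, −78 °C, slow addition) joins the two ketyl carbons while both oxygens are held on samarium. This favours the cis-diol on the ring, which is the 5,6-anti relationship of the target, and should give the free 5,6-diol tert-butyl ester F1. The acid treatment of step 16 then cleaves the ester and closes the γ-lactone, so the route is rejoined at 25.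

2. Step 11 (Barbier allylation). The π-facial selectivity may erode or reverse if the dioxolane oxygen binds indium, the δ-alkoxy allylindium may undergo 1,4-elimination, and syn-selectivity may be lost through E/Z equilibration of the allylmetal. Fallback: from bromide 10, palladium-catalysed borylation (B2pin2, Pd2(dba)3, toluene, 50 °C) should give the configurationally stable allylboronate F2. This adds to aldehyde 17 under Sc(OSO2CF3)3 catalysis through a tight boron chair transition state in which boron cannot chelate the dioxolane (the γ-substituent cis to CH2B gives the syn adduct), and work-up returns the route to 18.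

3. Step 13 (unmasking of enal and diol). The liberated secondary hydroxyl (future O6) may lactonise onto the tert-butyl ester, the isovalerate may migrate to the new diol, or the reactive enal may be lost during prolonged acid treatment. Fallback: from 20, H5IO6 in wet ethyl acetate (0 °C → rt) hydrolyses the acetal and the acetonide and cleaves the glycol in the same flask, so that no free diol accumulates. This makes no new compound (F0) and returns directly to 22, which is used at once in step 15.

Further compounds
F1 | step 15 | tert-butyl 2-[5,6-dihydroxy-10-methyl-8-(3-methylbutanoyloxy)-4-methylidene-1-oxo-3,10-epoxycyclodec-2-en-7-yl]prop-2-enoate (target numbering, configuration as in the target) | O[C@H]2[C@H](C(=C)C(=O)OC(C)(C)C)[C@H](OC(=O)CC(C)C)C[C@]1(C)OC(=CC1=O)C(=C)[C@H]2O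
F2 | step 11 | tert-butyl (2E)-3-[(4S)-2,2-dimethyl-1,3-dioxolan-4-yl]-2-[(4,4,5,5-tetramethyl-1,3,2-dioxaborolan-2-yl)methyl]prop-2-enoate | CC1(C)OB(C/C(=C\[C@H]2COC(C)(C)O2)C(=O)OC(C)(C)C)OC1(C)C
F0 | step 13 | none | none
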